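**Plan** (prostanoid locants: ester carbon C1, ring C8–C12, quaternary carbon C12)
Cuts: the O–acetyl bond; C10–Br and C10=C11 (back to the saturated ketone, whose only enolisable α-carbon is C10); the ring bond C8–C12 by a reverse 1,2-shift to a 1-alkynylcyclobutanol; then C6–C7 (sp2–sp), C8–C9 (alkynyl to carbinol carbon), C14=C15 and C12–C13 (allyl to quaternary carbon).
Feature: in the five-membered ring the ketone carbon C9 is flanked by the sp2 carbon C8 that carries the exocyclic (E)-alkene, and C8 is bonded to the oxygen-bearing quaternary carbon C12. This ketone / alkyne-carbon / migrated-carbon triad is what a cyclobutanol leaves when one ring bond shifts onto a π-activated alkyne.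
Forward: four-membered enediol → enol carbonate → Pd-catalysed asymmetric allylation → ozonolysis and Wittig reaction → ethynyl addition → Sonogashira coupling with the C1–C6 vinyl iodide → gold-catalysed enlargement of the four-membered ring to the five-membered ring (the only ring-forming event) → α-bromination, selenoxide elimination, desilylation, acetylation.
Stereo: C12 comes from the ligand-controlled allylation and passes through the 1,2-shift with retention (both carbinol epimers converge); 14Z from the Wittig reaction; 5E from hydrozirconation; 7E from anti addition of the migrating carbon and gold across the alkyne.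

Key step: step 8

Assumption: in step 2 the ligand (R)-(CF3)3-t-BuPHOX, i.e. (R)-4-tert-butyl-2-{2-[bis(4-trifluoromethylphenyl)phosphanyl]-5-(trifluoromethyl)phenyl}-4,5-dihydrooxazole, is taken to deliver the (S)-ketone; its mirror image would be used if the sense of induction proved opposite.

**Step 1**
Reactants: 1 1,2-bis(trimethylsilyloxy)cyclobut-1-ene; 2 allyl chloroformate
Product: 4 prop-2-en-1-yl 2-(trimethylsilyloxy)cyclobut-1-en-1-yl carbonate, via lithium enolate 3 (not isolated)
Conditions: MeLi (1.0 equiv), THF, 0 °C; then 2, −78 °C to 0 °C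
Reagents that add atoms: none
Why: MeLi cleaves one O–Si bond of the symmetrical bis-silyl enediol (Me4Si is lost) and the regiodefined lithium enolate is O-acylated by the chloroformate (enol carbonate formation), which fixes the siloxy-bearing carbon as the nucleophilic site of step 2; no stereocenter is formed, and any C-acylated isomer would lead to the same palladium enolate.

**Step 2**
Reactants: 4
Product: 5 (2S)-2-(prop-2-en-1-yl)-2-(trimethylsilyloxy)cyclobutan-1-one
Conditions: Pd2(dba)3 (2.5 mol %), (R)-(CF3)3-t-BuPHOX (6 mol %), toluene, 20 °C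
Reagents that add atoms: none
Why: Decarboxylative asymmetric allylic alkylation (Tsuji–Trost type): zerovalent palladium ionises the allyl carbonate, CO2 is lost, and the (π-allyl)palladium enolate couples at the siloxy-bearing carbon, where the chiral phosphinooxazoline ligand differentiates the two faces of the flat enolate carbon and so should set the quaternary C–O stereocenter as (S).

**Step 3**
Reactants: 5
Product: 7 2-[(1S)-2-oxo-1-(trimethylsilyloxy)cyclobutyl]acetaldehyde, via ozonide 6 (not isolated)
Conditions: O3, CH2Cl2, −78 °C; then PPh3, −78 °C to 23 °C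
Reagents that add atoms: ozone, [O-][O+]=O
Why: Ozonolysis with reductive work-up cleaves the only C=C bond to the aldehyde, while the ketone, the silyl ether and the stereocenter stay untouched.

**Step 4**
Reactants: 7; 8 hexyl(triphenyl)phosphonium bromide
Product: 10 (2S)-2-[(2Z)-oct-2-en-1-yl]-2-(trimethylsilyloxy)cyclobutan-1-one, via ylide 9 (not isolated)
Conditions: 8, NaN(SiMe3)2 (1.0 equiv), THF, 0 °C; then 7, −78 °C to 0 °C
Reagents that add atoms: none
Why: Wittig olefination with a non-stabilised ylide under lithium-free conditions gives the (Z)-alkene through the kinetically preferred cis-oxaphosphetane, and at −78 °C the unhindered aldehyde should react much faster than the cyclobutanone next to a fully substituted carbon.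

**Step 5**
Reactants: 10; 11 ethynylmagnesium bromide
Product: 12 (2S)-1-ethynyl-2-[(2Z)-oct-2-en-1-yl]-2-(trimethylsilyloxy)cyclobutan-1-ol (both C1 epimers)
Conditions: HC≡CMgBr (0.5 M in THF, 1.3 equiv), THF, −78 °C to −30 °C; NH4Cl (aq) at −30 °C
Reagents that add atoms: none
Why: Nucleophilic 1,2-addition of the alkynyl Grignard reagent to the strained ketone; the new carbinol center forms as a mixture of epimers, which is harmless because this carbon becomes the sp2 ketone carbon in step 8, and the low temperature and the magnesium counter-ion should hold back migration of the silyl group to the new alkoxide.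

**Step 6**
Reactants: 13 methyl hex-5-ynoate
Product: 15 methyl (5E)-6-iodohex-5-enoate, via alkenylzirconocene 14 (not isolated)
Conditions: Cp2Zr(H)Cl (1.2 equiv), THF, 23 °C; then I2, 0 °C
Reagents that add atoms: iodine, II
Why: Hydrozirconation adds Zr–H syn across the terminal alkyne with zirconium on the terminal carbon, and iodinolysis of the C–Zr bond with retention gives the (E)-vinyl iodide.

**Step 7**
Reactants: 12; 15
Product: 16 methyl (5E)-8-{(2S)-1-hydroxy-2-[(2Z)-oct-2-en-1-yl]-2-(trimethylsilyloxy)cyclobutyl}oct-5-en-7-ynoate (both ring C1 epimers)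
Conditions: PdCl2(PPh3)2 (3 mol %), CuI (6 mol %), Et3N, THF, 23 °C
Reagents that add atoms: none
Why: Sonogashira coupling joins the terminal alkyne to the vinyl iodide with retention of the (E) geometry and tolerates the free tertiary alcohol, the silyl ether and the ester.

**Step 8**
Reactants: 16
Product: 17 methyl (5E,7E)-7-{(2S)-2-[(2Z)-oct-2-en-1-yl]-5-oxo-2-(trimethylsilyloxy)cyclopentylidene}hept-5-enoate
Conditions: Ph3PAuNTf2 (2 mol %), CH2Cl2, 23 °C
Reagents that add atoms: none
Why: The cationic phosphine complex of monovalent gold binds the alkyne, and the cyclobutane bond between the carbinol carbon and the siloxy-bearing quaternary carbon migrates to the proximal alkyne carbon anti to gold while the hydroxyl becomes the ketone (semipinacol-type 1,2-shift), after which protodeauration releases the catalyst. The closest known reaction type is the gold-catalysed ring expansion of 1-alkynylcyclobutanols to (E)-2-alkylidenecyclopentanones. The five-membered ring is not closed by a cyclisation but grows from the four-membered ring by insertion of the alkyne carbon into that ring bond. The quaternary stereocenter migrates with retention because it keeps its three other substituents throughout a suprafacial 1,2-shift, both carbinol epimers give the same ketone because that carbon becomes sp2, and the exocyclic alkene is (E) because the migrating carbon and gold add anti across the alkyne and the C–Au bond is protonated with retention. The step needs migration of the quaternary carbon and not of the ring CH2, which the substrate should secure since that carbon is the more substituted one, carries an oxygen lone-pair donor and sits in the more congested bond; the silyl ether keeps that oxygen from adding to the alkyne, and strain release should let the shift outrun attack by the side-chain (Z)-alkene.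

**Step 9**
Reactants: 17
Product: 19 methyl (5E,7E)-7-{(2R)-4-bromo-2-[(2Z)-oct-2-en-1-yl]-5-oxo-2-(trimethylsilyloxy)cyclopentylidene}hept-5-enoate (both C4 epimers), via lithium enolate 18 (not isolated)
Conditions: LiN(SiMe3)2 (1.05 equiv), THF, −78 °C; then NBS (1.05 equiv), −78 °C
Reagents that add atoms: N-bromosuccinimide, O=C1CCC(=O)N1Br
Why: Kinetic deprotonation can take place only at C10, since the other α-carbon is sp2, and bromination of the lithium enolate (electrophilic α-bromination) puts bromine on that carbon; the new C–Br center is an inconsequential epimer mixture, and the alkenes should not compete with the enolate for NBS at −78 °C.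

**Step 10**
Reactants: 19
Product: 23 methyl (5E,7E)-7-{(2R)-4-bromo-2-[(2Z)-oct-2-en-1-yl]-5-oxo-2-(trimethylsilyloxy)cyclopent-3-en-1-ylidene}hept-5-enoate, via lithium bromo enolate 20 (not isolated), via selenide 21 (not isolated), via selenoxide 22 (not isolated)
Conditions: LiN(SiMe3)2 (1.1 equiv), THF, −78 °C; PhSeCl, −78 °C to −40 °C; then H2O2 (30 % aq), pyridine, CH2Cl2, 0 °C to 23 °C
Reagents that add atoms: none
Why: The remaining C10–H, acidified by bromine, is removed, the bromo enolate is selenenylated at carbon, and oxidation gives a selenoxide whose syn elimination (selenoxide elimination) can only take a hydrogen from C11, so the ring double bond forms with bromine kept on C10.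

**Step 11**
Reactants: 23
Product: 24 methyl (5E,7E)-7-{(2R)-4-bromo-2-hydroxy-2-[(2Z)-oct-2-en-1-yl]-5-oxocyclopent-3-en-1-ylidene}hept-5-enoate
Conditions: HF·pyridine, pyridine, THF, 0 °C
Reagents that add atoms: none
Why: Fluoride-driven cleavage of the tertiary trimethylsilyl ether (desilylation, strong Si–F bond) under pyridine-buffered conditions that should spare the bromo dienone, the ester and the alkenes.

**Step 12**
Reactants: 24
Product: 25 methyl (5E,7E)-7-{(2R)-2-acetoxy-4-bromo-2-[(2Z)-oct-2-en-1-yl]-5-oxocyclopent-3-en-1-ylidene}hept-5-enoate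
Conditions: Ac2O, DMAP, Et3N, CH2Cl2, 23 °C
Reagents that add atoms: acetic anhydride, CC(=O)OC(C)=O
Why: DMAP-catalysed acyl transfer acetylates the hindered tertiary alcohol without touching the stereocenter and should give the target.

**Compound list**
1 | 1,2-bis(trimethylsilyloxy)cyclobut-1-ene | C[Si](C)(C)OC1=C(O[Si](C)(C)C)CC1 | starting material
2 | allyl chloroformate (prop-2-en-1-yl carbonochloridate) | C=CCOC(Cl)=O | starting material
3 | lithium 2-(trimethylsilyloxy)cyclobut-1-en-1-olate | [Li+].[O-]C1=C(O[Si](C)(C)C)CC1 | intermediate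
4 | prop-2-en-1-yl 2-(trimethylsilyloxy)cyclobut-1-en-1-yl carbonate | C=CCOC(=O)OC1=C(O[Si](C)(C)C)CC1 | intermediate
5 | (2S)-2-(prop-2-en-1-yl)-2-(trimethylsilyloxy)cyclobutan-1-one | C=CC[C@@]1(O[Si](C)(C)C)CCC1=O | intermediate
6 | 3-{[(1S)-2-oxo-1-(trimethylsilyloxy)cyclobutyl]methyl}-1,2,4-trioxolane (secondary ozonide of 5) | C1(OCOO1)C[C@@]2(O[Si](C)(C)C)CCC2=O | intermediate
7 | 2-[(1S)-2-oxo-1-(trimethylsilyloxy)cyclobutyl]acetaldehyde | O=CC[C@@]1(O[Si](C)(C)C)CCC1=O | intermediate
8 | hexyl(triphenyl)phosphonium bromide | CCCCCC[P+](c1ccccc1)(c1ccccc1)c1ccccc1.[Br-] | starting material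
9 | hexylidene(triphenyl)phosphorane | CCCCCC=P(c1ccccc1)(c1ccccc1)c1ccccc1 | intermediate
10 | (2S)-2-[(2Z)-oct-2-en-1-yl]-2-(trimethylsilyloxy)cyclobutan-1-one | CCCCC/C=C\C[C@@]1(O[Si](C)(C)C)CCC1=O | intermediate
11 | ethynylmagnesium bromide | C#C[Mg]Br | starting material
12 | (2S)-1-ethynyl-2-[(2Z)-oct-2-en-1-yl]-2-(trimethylsilyloxy)cyclobutan-1-ol (both C1 epimers) | CCCCC/C=C\C[C@@]1(O[Si](C)(C)C)CCC1(O)C#C | intermediate
13 | methyl hex-5-ynoate | COC(=O)CCCC#C | starting material
14 | methyl (5E)-6-[chlorobis(cyclopentadienyl)zirconio]hex-5-enoate | COC(=O)CCC/C=C/[Zr](Cl)(C1C=CC=C1)C1C=CC=C1 | intermediate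
15 | methyl (5E)-6-iodohex-5-enoate | COC(=O)CCC/C=C/I | intermediate
16 | methyl (5E)-8-{(2S)-1-hydroxy-2-[(2Z)-oct-2-en-1-yl]-2-(trimethylsilyloxy)cyclobutyl}oct-5-en-7-ynoate (both ring C1 epimers) | CCCCC/C=C\C[C@@]1(O[Si](C)(C)C)CCC1(O)C#C/C=C/CCCC(=O)OC | intermediate
17 | methyl (5E,7E)-7-{(2S)-2-[(2Z)-oct-2-en-1-yl]-5-oxo-2-(trimethylsilyloxy)cyclopentylidene}hept-5-enoate | CCCCC/C=C\C[C@@]1(O[Si](C)(C)C)CCC(=O)/C1=C/C=C/CCCC(=O)OC | intermediate
18 | lithium enolate of 17 (enolate double bond between the ketone carbon and the ring CH; quaternary center and alkenes as in 17) | [Li+].CCCCC/C=C\C[C@@]1(O[Si](C)(C)C)CC=C([O-])/C1=C/C=C/CCCC(=O)OC | intermediate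
19 | methyl (5E,7E)-7-{(2R)-4-bromo-2-[(2Z)-oct-2-en-1-yl]-5-oxo-2-(trimethylsilyloxy)cyclopentylidene}hept-5-enoate (both C4 epimers) | CCCCC/C=C\C[C@@]1(O[Si](C)(C)C)CC(Br)C(=O)/C1=C/C=C/CCCC(=O)OC | intermediate
20 | lithium enolate of 19 (bromine on the enolate carbon; quaternary center and alkenes as in 19) | [Li+].CCCCC/C=C\C[C@@]1(O[Si](C)(C)C)CC(Br)=C([O-])/C1=C/C=C/CCCC(=O)OC | intermediate
21 | methyl (5E,7E)-7-{(2R)-4-bromo-2-[(2Z)-oct-2-en-1-yl]-5-oxo-4-(phenylselanyl)-2-(trimethylsilyloxy)cyclopentylidene}hept-5-enoate (both C4 epimers) | CCCCC/C=C\C[C@@]1(O[Si](C)(C)C)CC(Br)([Se]c2ccccc2)C(=O)/C1=C/C=C/CCCC(=O)OC | intermediate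
22 | selenoxide of 21 (4-bromo-4-(phenylseleninyl) compound; mixture of isomers at C4 and at selenium) | CCCCC/C=C\C[C@@]1(O[Si](C)(C)C)CC(Br)([Se](=O)c2ccccc2)C(=O)/C1=C/C=C/CCCC(=O)OC | intermediate
23 | methyl (5E,7E)-7-{(2R)-4-bromo-2-[(2Z)-oct-2-en-1-yl]-5-oxo-2-(trimethylsilyloxy)cyclopent-3-en-1-ylidene}hept-5-enoate | CCCCC/C=C\C[C@@]1(O[Si](C)(C)C)C=C(Br)C(=O)/C1=C/C=C/CCCC(=O)OC | intermediate
24 | methyl (5E,7E)-7-{(2R)-4-bromo-2-hydroxy-2-[(2Z)-oct-2-en-1-yl]-5-oxocyclopent-3-en-1-ylidene}hept-5-enoate | CCCCC/C=C\C[C@@]1(O)C=C(Br)C(=O)/C1=C/C=C/CCCC(=O)OC | intermediate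
25 | methyl (5E,7E)-7-{(2R)-2-acetoxy-4-bromo-2-[(2Z)-oct-2-en-1-yl]-5-oxocyclopent-3-en-1-ylidene}hept-5-enoate | CCCCC/C=C\C[C@@]1(OC(C)=O)C=C(Br)C(=O)/C1=C/C=C/CCCC(=O)OC | target

**Step count**
Total: 12 steps. Longest linear sequence: 11 steps (1 → 4 → 5 → 7 → 10 → 12 → 16 → 17 → 19 → 23 → 24 → 25); step 6 is a one-step side branch.

**Steps most likely to fail**

Step 8. The 1,2-shift may lose the race against other reactions of the gold-bound alkyne: attack by the side-chain (Z)-alkene (enyne cycloisomerisation), or protodesilylation followed by addition of the freed tertiary hydroxyl to the alkyne. The fallback sets out from 10 and returns at 17; it enlarges the ring at the ketone stage, before any alkyne is present, by a β-oxido carbenoid rearrangement and then builds the alkylidene by aldol condensation. LiCHBr2 (from CH2Br2 and lithium 2,2,6,6-tetramethylpiperidide, THF, −90 °C) adds to 10 to give the dibromomethyl carbinol F1. n-BuLi (2.1 equiv, −95 to −78 °C) deprotonates the hydroxyl and exchanges one bromine, and the carbenoid rearranges with migration of the quaternary carbon (retention) and loss of LiBr to the ring-enlarged lithium enolate F2. This regiodefined enolate is trapped in the same flask with methyl (5E)-7-oxohept-5-enoate F3 (made from methyl 5-oxopentanoate and Ph3P=CHCHO) to give the aldol F4. Mesylation and elimination (MsCl, Et3N; then DBU) should give 17, the (7E) isomer being separated from any (7Z) isomer.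

Step 2. The small, nearly symmetrical cyclobutenolate may be poorly differentiated by the ligand (low enantiomeric purity), or the strained palladium enolate may be protonated before it is allylated. The fallback sets out from 1 and returns at 5; it makes the stereocenter by catalytic asymmetric addition to a ketone instead of enolate alkylation. Br2 (pentane, −60 °C) converts 1 into cyclobutane-1,2-dione F5. Enantioselective allylboration of one carbonyl (allylB(OiPr)2, (S)-3,3′-dibromo-BINOL as catalyst, toluene, −35 °C; the antipodal catalyst if needed) should give (2S)-2-hydroxy-2-(prop-2-en-1-yl)cyclobutan-1-one F6, the mono-adduct being much less electrophilic than the dione. Silylation (TMSCl, imidazole, DMF) gives 5.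

Step 10. C-selenenylation of the hindered bromo enolate may give way to transfer of bromine to selenium or to O-selenenylation, so that bromine is lost or the elimination does not take place. The fallback sets out from 17 and returns at 24; it makes the ring double bond first and brings bromine in as a nucleophile. Dehydrogenation of the lithium enolate of 17 with N-tert-butylbenzenesulfinimidoyl chloride (LiN(iPr)2, THF, −78 °C) gives the cross-conjugated dienone F7. Nucleophilic epoxidation of the ring enone (t-BuOOH, DBU, CH2Cl2, 0 °C) gives the epoxy ketone F8. Aqueous HBr (acetone, 0 °C) opens the epoxide at the carbon next to the ketone to the bromohydrin F9, which loses water and the silyl group under the same conditions to give 24.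

**Further compounds**
F1 | step 8 | (2S)-1-(dibromomethyl)-2-[(2Z)-oct-2-en-1-yl]-2-(trimethylsilyloxy)cyclobutan-1-ol (both C1 epimers) | CCCCC/C=C\C[C@@]1(O[Si](C)(C)C)CCC1(O)C(Br)Br
F2 | step 8 | lithium (3S)-3-[(2Z)-oct-2-en-1-yl]-3-(trimethylsilyloxy)cyclopent-1-en-1-olate | [Li+].CCCCC/C=C\C[C@@]1(O[Si](C)(C)C)CCC([O-])=C1
F3 | step 8 | methyl (5E)-7-oxohept-5-enoate | COC(=O)CCC/C=C/C=O
F4 | step 8 | methyl (5E)-7-hydroxy-7-{(2S)-2-[(2Z)-oct-2-en-1-yl]-5-oxo-2-(trimethylsilyloxy)cyclopentyl}hept-5-enoate (mixture at the two new centers) | CCCCC/C=C\C[C@@]1(O[Si](C)(C)C)CCC(=O)C1C(O)/C=C/CCCC(=O)OC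
F5 | step 2 | cyclobutane-1,2-dione | O=C1CCC1=O
F6 | step 2 | (2S)-2-hydroxy-2-(prop-2-en-1-yl)cyclobutan-1-one | C=CC[C@@]1(O)CCC1=O
F7 | step 10 | methyl (5E,7E)-7-{(2R)-2-[(2Z)-oct-2-en-1-yl]-5-oxo-2-(trimethylsilyloxy)cyclopent-3-en-1-ylidene}hept-5-enoate | CCCCC/C=C\C[C@@]1(O[Si](C)(C)C)C=CC(=O)/C1=C/C=C/CCCC(=O)OC
F8 | step 10 | epoxide of F7 at the ring C=C bond (epoxy ketone; quaternary center and other alkenes unchanged) | CCCCC/C=C\C[C@@]1(O[Si](C)(C)C)C2OC2C(=O)/C1=C/C=C/CCCC(=O)OC
F9 | step 10 | bromohydrin from F8 (bromine on the carbon next to the ketone and hydroxyl on the carbon next to the quaternary center; quaternary center unchanged) | CCCCC/C=C\C[C@@]1(O[Si](C)(C)C)C(O)C(Br)C(=O)/C1=C/C=C/CCCC(=O)OC
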